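The three C2–aryl bonds of the 2,3-dihydrobenzofuran rings A, B and C are cut together: each C2 carries the same 4-hydroxyphenyl group, trans to the aryl substituent on C3. In one operation a tris(dihydrobenzofuran-2-carboxylic acid) loses three molecules of CO2 and each planar C2 radical is arylated by 4-bromoanisole (three equivalents) anti to C3, so three bonds and three stereocentres form at once. The precursor has C3 fixed as R (ring A), S (ring B) and R (ring C), C2 undefined, five methyl ethers and a chlorine on C4 of ring A; it comes from three rhodium-catalysed conjugate arylations of 5-halo-7-methoxycoumarins and lactone ring contraction. The phenols are freed before the acid-sensitive stilbene is built.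

Key step: step 12

Remarks on the chemistry:
- Benzofuran numbering is used for the three dihydrobenzofurans. Ring A carries the styryl group on C4 (chlorine until step 15), ring B is central, and ring C carries the 3,5-dioxygenated phenyl on C3. The target is trans in every ring: A (2R,3R), B (2S,3S), C (2R,3R).
- Assumption: 2-bromo- and 2-chloro-4,6-dimethoxybenzaldehyde are bought (each is otherwise one Vilsmeier formylation from the 1-halo-3,5-dimethoxybenzene). The coumarins are built from them because ring closure of a 3-halo-5-methoxyphenol could occur at either ortho position.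
- Step 12 consumes three molecules of 4-bromoanisole 19 per molecule of tris-acid 18, one for each carboxyl group. The first is entered as the reactant, and the second and third are entered under the reagents that add atoms.
- The methyl ethers are cleaved before the alkene exists. A 4-styryl-3-aryl-dihydrobenzofuran whose C3 aryl ring has a free, oxygen-activated ortho position (C5 of ring B) is expected to close a seven-membered ring once its alkene is protonated.

Step 1
Reactants: 1 2-bromo-4,6-dimethoxybenzaldehyde
Product: 2 2-bromo-6-hydroxy-4-methoxybenzaldehyde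
Conditions: BCl3 (1.5 equiv), CH2Cl2, −78 to 0 °C; aq. work-up
Reagents that add atoms: none
Why: Chelation-controlled ether cleavage, in which BCl3 binds between the aldehyde oxygen and the ortho methoxy group and removes only that methyl group, so the halogen is fixed at the future C5 of the coumarin without any regiochemical choice.

Step 2
Reactants: 2 2-bromo-6-hydroxy-4-methoxybenzaldehyde; 3 ethyl (triphenylphosphoranylidene)acetate
Product: 5 5-bromo-7-methoxycoumarin, via bromo hydroxycinnamate 4 (not isolated)
Conditions: PhNEt2, 210 °C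
Reagents that add atoms: none
Why: Wittig olefination gives the 2-hydroxycinnamate, which at this temperature equilibrates to the Z isomer and lactonises with loss of ethanol, the standard route from salicylaldehydes to 3,4-unsubstituted coumarins.

Step 3
Reactants: 5 5-bromo-7-methoxycoumarin; 6 3,5-dimethoxyphenylboronic acid
Product: 7 (4R)-5-bromo-4-(3,5-dimethoxyphenyl)-7-methoxy-3,4-dihydrocoumarin
Conditions: [Rh(OH)(cod)]2 (2.5 mol%), (R)-SEGPHOS (6 mol%, premixed), 6 (3 equiv), 1,4-dioxane/H2O 10:1, 60 °C
Reagents that add atoms: none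
Why: Hayashi–Miyaura asymmetric 1,4-addition of an arylboronic acid to a coumarin in a base-free aqueous medium that leaves the lactone and the aryl bromide untouched; the new C4 centre is set by the ligand, (R)-SEGPHOS being expected to give the (4R)-lactone, and it later becomes C3 of ring C.

Step 4
Reactants: 7 (4R)-5-bromo-4-(3,5-dimethoxyphenyl)-7-methoxy-3,4-dihydrocoumarin
Product: 8 (4R)-4-(3,5-dimethoxyphenyl)-5-(5,5-dimethyl-1,3,2-dioxaborinan-2-yl)-7-methoxy-3,4-dihydrocoumarin
Conditions: bis(neopentyl glycolato)diboron (1.5 equiv), PdCl2(dppf) (5 mol%), KOAc (3 equiv), 1,4-dioxane, 90 °C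
Reagents that add atoms: bis(neopentyl glycolato)diboron, SMILES CC1(C)COB(OC1)B1OCC(C)(C)CO1
Why: Miyaura borylation of the aryl bromide under anhydrous acetate conditions that an aryl lactone tolerates; the neopentyl glycol ester is chosen because it hydrolyses in aqueous dioxane and then transmetalates to the Rh–OH complex derived from [Rh(OH)(cod)]2 without added base.

Step 5
Reactants: 8 (4R)-4-(3,5-dimethoxyphenyl)-5-(5,5-dimethyl-1,3,2-dioxaborinan-2-yl)-7-methoxy-3,4-dihydrocoumarin; 5 5-bromo-7-methoxycoumarin
Product: 9 (4S)-5-bromo-4-[(4R)-4-(3,5-dimethoxyphenyl)-7-methoxy-2-oxochroman-5-yl]-7-methoxy-3,4-dihydrocoumarin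
Conditions: [Rh(OH)(cod)]2 (2.5 mol%), (S)-SEGPHOS (6 mol%, premixed), 5 (3 equiv), 1,4-dioxane/H2O 10:1, 60 °C
Reagents that add atoms: none
Why: The same asymmetric 1,4-addition with the boronate as limiting partner and the coumarin in excess; the new centre (future C3 of ring B) is set under catalyst control by the enantiomeric ligand, (S)-SEGPHOS being expected to give 4S, while the existing 4R centre and its lactone are spectators in the base-free medium.

Step 6
Reactants: 9 (4S)-5-bromo-4-[(4R)-4-(3,5-dimethoxyphenyl)-7-methoxy-2-oxochroman-5-yl]-7-methoxy-3,4-dihydrocoumarin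
Product: 10 (4S)-4-[(4R)-4-(3,5-dimethoxyphenyl)-7-methoxy-2-oxochroman-5-yl]-5-(5,5-dimethyl-1,3,2-dioxaborinan-2-yl)-7-methoxy-3,4-dihydrocoumarin
Conditions: bis(neopentyl glycolato)diboron (1.5 equiv), PdCl2(dppf) (5 mol%), KOAc (3 equiv), 1,4-dioxane, 90 °C
Reagents that add atoms: bis(neopentyl glycolato)diboron, SMILES CC1(C)COB(OC1)B1OCC(C)(C)CO1
Why: Miyaura borylation as in step 4; both lactones, the ethers and the two stereocentres are inert to palladium and the acetate base.

Step 7
Reactants: 11 2-chloro-4,6-dimethoxybenzaldehyde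
Product: 12 2-chloro-6-hydroxy-4-methoxybenzaldehyde
Conditions: BCl3 (1.5 equiv), CH2Cl2, −78 to 0 °C; aq. work-up
Reagents that add atoms: none
Why: Chelation-controlled cleavage of the methoxy group next to the aldehyde, as in step 1.

Step 8
Reactants: 12 2-chloro-6-hydroxy-4-methoxybenzaldehyde; 3 ethyl (triphenylphosphoranylidene)acetate
Product: 14 5-chloro-7-methoxycoumarin, via chloro hydroxycinnamate 13 (not isolated)
Conditions: PhNEt2, 210 °C
Reagents that add atoms: none
Why: Wittig olefination followed by thermal isomerisation and lactonisation, as in step 2.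

Step 9
Reactants: 10 (4S)-4-[(4R)-4-(3,5-dimethoxyphenyl)-7-methoxy-2-oxochroman-5-yl]-5-(5,5-dimethyl-1,3,2-dioxaborinan-2-yl)-7-methoxy-3,4-dihydrocoumarin; 14 5-chloro-7-methoxycoumarin
Product: 15 tris-lactone chloride (4R)-5-chloro-4-{(4S)-4-[(4R)-4-(3,5-dimethoxyphenyl)-7-methoxy-2-oxochroman-5-yl]-7-methoxy-2-oxochroman-5-yl}-7-methoxy-3,4-dihydrocoumarin
Conditions: [Rh(OH)(cod)]2 (2.5 mol%), (R)-SEGPHOS (6 mol%, premixed), 14 (3 equiv), 1,4-dioxane/H2O 10:1, 60 °C
Reagents that add atoms: none
Why: Third asymmetric 1,4-addition, now onto the chloro coumarin, whose carbon–chlorine bond is inert to rhodium; (R)-SEGPHOS should set the new centre as 4R (future C3 of ring A) under catalyst control, and the two existing centres are spectators.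

Step 10
Reactants: 15 tris-lactone chloride
Product: 17 tris(3-bromo lactone) of 15 (C3 of each lactone brominated as a mixture of epimers; C4 centres R/S/R unchanged), via tris(silyl ketene acetal) 16 (not isolated)
Conditions: TMSCl (6 equiv), LiN(SiMe3)2 (4 equiv), THF, −78 °C; then NBS (3.1 equiv), −78 °C
Reagents that add atoms: N-bromosuccinimide, SMILES O=C1CCC(=O)N1Br
Why: Internal-quench silylation turns each lactone enolate into its ketene silyl acetal as soon as it forms, which avoids a free trianion and its collapse to a ketene, and the acetals then take up electrophilic bromine at −78 °C far faster than the methoxyarenes (α-halogenation of esters through silyl ketene acetals); the new C3 centres need no control and the C4 centres are not enolisable.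

Step 11
Reactants: 17 tris(3-bromo lactone)
Product: 18 tris-acid (3R)-4-chloro-3-{(3S)-2-carboxy-3-[(3R)-2-carboxy-3-(3,5-dimethoxyphenyl)-6-methoxy-2,3-dihydrobenzofuran-4-yl]-6-methoxy-2,3-dihydrobenzofuran-4-yl}-6-methoxy-2,3-dihydrobenzofuran-2-carboxylic acid (each C2 as a mixture of epimers)
Conditions: NaOH (1 M aq., 9 equiv), THF, 0 to 25 °C; then HCl to pH 2
Reagents that add atoms: sodium hydroxide, SMILES [Na+].[OH-]
Why: Hydroxide opens each aryl lactone to a phenoxide and an α-bromo carboxylate, and the phenoxide displaces bromide in a 5-exo-tet intramolecular Williamson etherification, so each six-membered lactone contracts to a dihydrobenzofuran whose former lactone carbonyl is now the C2 carboxyl group; the C3 centres (R, S, R) are untouched.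

Step 12
Reactants: 18 tris-acid; 19 4-bromoanisole (three molecules incorporated per molecule of 18)
Product: 20 (2R,3R)-4-chloro-3-{(2S,3S)-3-[(2R,3R)-3-(3,5-dimethoxyphenyl)-6-methoxy-2-(4-methoxyphenyl)-2,3-dihydrobenzofuran-4-yl]-6-methoxy-2-(4-methoxyphenyl)-2,3-dihydrobenzofuran-4-yl}-6-methoxy-2-(4-methoxyphenyl)-2,3-dihydrobenzofuran
Conditions: 19 (9 equiv in all), Ir[dF(CF3)ppy]2(dtbbpy)PF6 (3 mol%), NiCl2(dme) (30 mol%), dtbbpy (40 mol%), Cs2CO3 (4.5 equiv), DMF, blue LEDs (450 nm), 25 °C, argon
Reagents that add atoms: 4-bromoanisole (second equivalent of 19), SMILES COc1ccc(Br)cc1; 4-bromoanisole (third equivalent of 19), SMILES COc1ccc(Br)cc1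
Why: Each caesium carboxylate is oxidised by the excited trivalent iridium complex and loses CO2 to give a planar α-aryloxy radical at C2, which is captured by the divalent arylnickel bromide formed from zerovalent nickel and 4-bromoanisole; reductive elimination from trivalent nickel forms the C2–aryl bond and the reduced iridium complex returns the monovalent nickel to the zerovalent state. The closest known reaction type is the iridium/nickel metallaphotoredox decarboxylative arylation of α-oxy and α-amino acids with aryl bromides, here run three times on one substrate; no ring is closed. The three new stereocentres (C2 of rings A, B and C) are each set by 1,2-induction from the neighbouring C3 centre: the bulky C3 aryl group shields one face of the flat radical and of the nickel alkyl, so the anisyl group should end up trans, giving (2R,3R), (2S,3S) and (2R,3R), and both C2 epimers of each acid converge on the same product. The step needs bromide-over-chloride selectivity at nickel, which the hindered and unactivated aryl chloride of ring A should secure at room temperature. It also needs reductive elimination to outrun β-hydride loss towards the aromatic benzofuran, which bipyridine-ligated nickel favours for secondary alkyl partners. The carboxyl carbons are the former coumarin carbonyls and leave the molecule here, one molecule of 19 being consumed for each of them.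

Step 13
Reactants: 20 octa-O-methyl chloride
Product: 22 octaacetate chloride (the eight methyl groups of 20 replaced by acetyl; six stereocentres unchanged), via octaphenol chloride 21 (not isolated)
Conditions: BBr3 (24 equiv), CH2Cl2, −78 to 0 °C; MeOH then pyridine, −78 °C, evaporate; then Ac2O, pyridine, DMAP (cat.), 25 °C
Reagents that add atoms: acetic anhydride, SMILES CC(=O)OC(C)=O
Why: Exhaustive Lewis-acid ether cleavage is carried out while no alkene is present, so the only acid-labile units are the trans-2-aryl-dihydrobenzofurans, which reclose to the trans isomer if they ionise; buffered quench and direct peracetylation (nucleophilic acyl substitution) should give a stable octaacetate, and the aryl chloride is inert throughout.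

Step 14
Reactants: 23 caffeic acid
Product: 25 3,4-diacetoxystyrene, via 3,4-dihydroxystyrene 24 (not isolated)
Conditions: Et3N, DMF, 100 °C, argon; then Ac2O, 25 °C
Reagents that add atoms: acetic anhydride, SMILES CC(=O)OC(C)=O
Why: Base-promoted thermal decarboxylation of a 4-hydroxycinnamic acid through its quinone methide tautomer gives the vinylcatechol, which is acetylated in the same flask before it can polymerise or oxidise.

Step 15
Reactants: 22 octaacetate chloride; 25 3,4-diacetoxystyrene
Product: 26 deca-acetate of the target (E-stilbene; A 2R,3R; B 2S,3S; C 2R,3R)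
Conditions: Pd2(dba)3 (2.5 mol%), [HP(t-Bu)3]BF4 (6 mol%), Cy2NMe (1.5 equiv), 25 (2 equiv), 1,4-dioxane, 100 °C
Reagents that add atoms: none
Why: Mizoroki–Heck reaction of an aryl chloride under tri-tert-butylphosphine-ligated palladium, a system suited to hindered and unactivated chlorides; syn insertion and syn β-hydride elimination give the (E)-stilbene, and the aryl acetates and the six stereocentres are inert to the hindered amine base.

Step 16
Reactants: 26 deca-acetate of the target
Product: 27 CNP0099535.1 (target)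
Conditions: K2CO3, MeOH/THF (degassed), 0 °C; AcOH
Reagents that add atoms: none
Why: Carbonate-mediated methanolysis (transesterification) of the ten aryl acetates at 0 °C frees the phenols under non-acidic conditions, so the stilbene and the trans-dihydrobenzofurans are never exposed to protonation, and degassing protects the catechol.

Compound list
1 | 2-bromo-4,6-dimethoxybenzaldehyde | COc1cc(OC)c(C=O)c(Br)c1 | starting material
2 | 2-bromo-6-hydroxy-4-methoxybenzaldehyde | COc1cc(O)c(C=O)c(Br)c1 | intermediate
3 | ethyl (triphenylphosphoranylidene)acetate | CCOC(=O)C=P(c1ccccc1)(c1ccccc1)c1ccccc1 | starting material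
4 | ethyl 3-(2-bromo-6-hydroxy-4-methoxyphenyl)prop-2-enoate (E/Z) | CCOC(=O)C=Cc1c(O)cc(OC)cc1Br | intermediate (not isolated)
5 | 5-bromo-7-methoxycoumarin | COc1cc(Br)c2C=CC(=O)Oc2c1 | intermediate
6 | 3,5-dimethoxyphenylboronic acid | COc1cc(OC)cc(B(O)O)c1 | starting material
7 | (4R)-5-bromo-4-(3,5-dimethoxyphenyl)-7-methoxy-3,4-dihydrocoumarin | COc1cc(Br)c2c(c1)OC(=O)C[C@@H]2c1cc(OC)cc(OC)c1 | intermediate
8 | (4R)-4-(3,5-dimethoxyphenyl)-5-(5,5-dimethyl-1,3,2-dioxaborinan-2-yl)-7-methoxy-3,4-dihydrocoumarin | COc1cc(B3OCC(C)(C)CO3)c2c(c1)OC(=O)C[C@@H]2c1cc(OC)cc(OC)c1 | intermediate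
9 | (4S)-5-bromo-4-[(4R)-4-(3,5-dimethoxyphenyl)-7-methoxy-2-oxochroman-5-yl]-7-methoxy-3,4-dihydrocoumarin | COc1cc(Br)c2c(c1)OC(=O)C[C@H]2c1cc(OC)cc2c1[C@@H](c1cc(OC)cc(OC)c1)CC(=O)O2 | intermediate
10 | (4S)-4-[(4R)-4-(3,5-dimethoxyphenyl)-7-methoxy-2-oxochroman-5-yl]-5-(5,5-dimethyl-1,3,2-dioxaborinan-2-yl)-7-methoxy-3,4-dihydrocoumarin | COc1cc(B3OCC(C)(C)CO3)c2c(c1)OC(=O)C[C@H]2c1cc(OC)cc2c1[C@@H](c1cc(OC)cc(OC)c1)CC(=O)O2 | intermediate
11 | 2-chloro-4,6-dimethoxybenzaldehyde | COc1cc(OC)c(C=O)c(Cl)c1 | starting material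
12 | 2-chloro-6-hydroxy-4-methoxybenzaldehyde | COc1cc(O)c(C=O)c(Cl)c1 | intermediate
13 | ethyl 3-(2-chloro-6-hydroxy-4-methoxyphenyl)prop-2-enoate (E/Z) | CCOC(=O)C=Cc1c(O)cc(OC)cc1Cl | intermediate (not isolated)
14 | 5-chloro-7-methoxycoumarin | COc1cc(Cl)c2C=CC(=O)Oc2c1 | intermediate
15 | tris-lactone chloride, (4R)-5-chloro-4-{(4S)-4-[(4R)-4-(3,5-dimethoxyphenyl)-7-methoxy-2-oxochroman-5-yl]-7-methoxy-2-oxochroman-5-yl}-7-methoxy-3,4-dihydrocoumarin | COc1cc(Cl)c2c(c1)OC(=O)C[C@@H]2c1cc(OC)cc2c1[C@H](c1cc(OC)cc3c1[C@@H](c1cc(OC)cc(OC)c1)CC(=O)O3)CC(=O)O2 | intermediate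
16 | tris(trimethylsilyl ketene acetal) of 15 (each lactone as its 2-trimethylsilyloxy-4H-chromene) | COc1cc(Cl)c2c(c1)OC(O[Si](C)(C)C)=C[C@@H]2c1cc(OC)cc2c1[C@H](c1cc(OC)cc3c1[C@@H](c1cc(OC)cc(OC)c1)C=C(O[Si](C)(C)C)O3)C=C(O[Si](C)(C)C)O2 | intermediate (not isolated)
17 | tris(3-bromo lactone) of 15 (C3 epimer mixtures; C4 R, S, R) | COc1cc(Cl)c2c(c1)OC(=O)C(Br)[C@@H]2c1cc(OC)cc2c1[C@H](c1cc(OC)cc3c1[C@@H](c1cc(OC)cc(OC)c1)C(Br)C(=O)O3)C(Br)C(=O)O2 | intermediate
18 | tris-acid, (3R)-4-chloro-3-{(3S)-2-carboxy-3-[(3R)-2-carboxy-3-(3,5-dimethoxyphenyl)-6-methoxy-2,3-dihydrobenzofuran-4-yl]-6-methoxy-2,3-dihydrobenzofuran-4-yl}-6-methoxy-2,3-dihydrobenzofuran-2-carboxylic acid (C2 epimer mixtures) | OC(=O)C1Oc2cc(OC)cc([C@@H]3c4c(Cl)cc(OC)cc4OC3C(=O)O)c2[C@@H]1c1cc(OC)cc2c1[C@@H](c1cc(OC)cc(OC)c1)C(C(=O)O)O2 | intermediate (key-step precursor)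
19 | 4-bromoanisole | COc1ccc(Br)cc1 | starting material
20 | octa-O-methyl chloride, (2R,3R)-4-chloro-3-{(2S,3S)-3-[(2R,3R)-3-(3,5-dimethoxyphenyl)-6-methoxy-2-(4-methoxyphenyl)-2,3-dihydrobenzofuran-4-yl]-6-methoxy-2-(4-methoxyphenyl)-2,3-dihydrobenzofuran-4-yl}-6-methoxy-2-(4-methoxyphenyl)-2,3-dihydrobenzofuran | COc1ccc([C@H]2Oc3cc(OC)cc([C@@H]4c5c(Cl)cc(OC)cc5O[C@H]4c4ccc(OC)cc4)c3[C@@H]2c2cc(OC)cc3c2[C@@H](c2cc(OC)cc(OC)c2)[C@H](c2ccc(OC)cc2)O3)cc1 | intermediate (key-step product)
21 | octaphenol chloride (20 with all eight methoxy groups as hydroxy) | Oc1ccc([C@H]2Oc3cc(O)cc([C@@H]4c5c(Cl)cc(O)cc5O[C@H]4c4ccc(O)cc4)c3[C@@H]2c2cc(O)cc3c2[C@@H](c2cc(O)cc(O)c2)[C@H](c2ccc(O)cc2)O3)cc1 | intermediate (not isolated)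
22 | octaacetate chloride (21 with all eight hydroxy groups acetylated) | CC(=O)Oc1ccc([C@H]2Oc3cc(OC(C)=O)cc([C@@H]4c5c(Cl)cc(OC(C)=O)cc5O[C@H]4c4ccc(OC(C)=O)cc4)c3[C@@H]2c2cc(OC(C)=O)cc3c2[C@@H](c2cc(OC(C)=O)cc(OC(C)=O)c2)[C@H](c2ccc(OC(C)=O)cc2)O3)cc1 | intermediate
23 | caffeic acid | OC(=O)/C=C/c1ccc(O)c(O)c1 | starting material
24 | 3,4-dihydroxystyrene | C=Cc1ccc(O)c(O)c1 | intermediate (not isolated)
25 | 3,4-diacetoxystyrene | CC(=O)Oc1ccc(C=C)cc1OC(C)=O | intermediate
26 | deca-acetate of the target (ring A C4 carries the (E)-3,4-diacetoxystyryl group) | CC(=O)Oc1ccc([C@H]2Oc3cc(OC(C)=O)cc([C@@H]4c5c(/C=C/c6ccc(OC(C)=O)c(OC(C)=O)c6)cc(OC(C)=O)cc5O[C@H]4c4ccc(OC(C)=O)cc4)c3[C@@H]2c2cc(OC(C)=O)cc3c2[C@@H](c2cc(OC(C)=O)cc(OC(C)=O)c2)[C@H](c2ccc(OC(C)=O)cc2)O3)cc1 | intermediate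
27 | CNP0099535.1 | Oc1ccc([C@H]2Oc3cc(O)cc([C@@H]4c5c(/C=C/c6ccc(O)c(O)c6)cc(O)cc5O[C@H]4c4ccc(O)cc4)c3[C@@H]2c2cc(O)cc3c2[C@@H](c2cc(O)cc(O)c2)[C@H](c2ccc(O)cc2)O3)cc1 | target

Total step count: 16.
Longest linear sequence: 13 steps (steps 1, 2, 3, 4, 5, 6, 9, 10, 11, 12, 13, 15, 16).

Steps most likely to fail:

1. Step 12. The threefold coupling may stop short through protodecarboxylation at one site. The nickel alkyl may lose a β-hydride and aromatise a ring to the benzofuran, face selectivity at one of the C2 radicals may be poor, or turnover with the electron-rich aryl bromide may be slow. The fallback sets out from 18: the three acids are esterified with N-hydroxyphthalimide (DIC, DMAP cat., CH2Cl2) to the tris(N-acyloxyphthalimide) F1. F1 is then coupled with three equivalents of (4-methoxyphenyl)zinc chloride under NiCl2(dme)/dtbbpy in THF/DMF at 25 °C, a decarboxylative Negishi arylation of redox-active esters. The same C2 radicals arise by thermal single-electron reduction, without light and without an aryl bromide, the same 1,2-induction applies, and the route is rejoined at 20.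

2. Step 9 (step 5 is exposed to the same risk in a smaller molecule). Insertion of the hindered aryl–Rh intermediate into the peri-substituted, electron-rich coumarin may be slower than protodeboronation, and the existing centres may oppose the ligand and lower the facial selectivity. The fallback sets out from 10 and 14: oxidative Heck arylation of the coumarin at C4 (Pd(OAc)2, 1,10-phenanthroline, O2, DMF, 80 °C) gives the 4-arylcoumarin F2, in which the new carbon is still flat and rotamers about the new aryl bond are of no consequence. CuH-catalysed conjugate reduction (Cu(OAc)2, DTBM-SEGPHOS in the enantiomer that gives 4R, (EtO)2MeSiH, t-BuOH, toluene) then sets the centre by hydride delivery and returns to 15.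

3. Step 10. Chemoselectivity may be lost through bromination of the methoxy-activated rings or double bromination, the aryl-ester enolates may fragment to ketenes before they are silylated, and the bromides may later lose HBr towards 4-arylcoumarins in step 11. The fallback sets out from 15 by way of 16: Rubottom oxidation of the tris(silyl ketene acetal) with mCPBA and fluoride work-up gives the tris(3-hydroxy lactone) F3. Mesylation (MsCl, Et3N, CH2Cl2, 0 °C) gives the tris(3-mesyloxy lactone) F4, and aqueous NaOH as in step 11 closes the three furan rings by sulfonate displacement, returning to 18.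

Further compounds
F1 | step 12 | tris(N-acyloxyphthalimide) of 18 (each C2 carboxyl group as its N-hydroxyphthalimide ester) | O=C(ON5C(=O)c6ccccc6C5=O)C1Oc2cc(OC)cc([C@@H]3c4c(Cl)cc(OC)cc4OC3C(=O)ON3C(=O)c4ccccc4C3=O)c2[C@@H]1c1cc(OC)cc2c1[C@@H](c1cc(OC)cc(OC)c1)C(C(=O)ON1C(=O)c3ccccc3C1=O)O2
F2 | step 9 | 5-chloro-4-{(4S)-4-[(4R)-4-(3,5-dimethoxyphenyl)-7-methoxy-2-oxochroman-5-yl]-7-methoxy-2-oxochroman-5-yl}-7-methoxycoumarin | COc1cc(Cl)c2c(c1)OC(=O)C=C2c1cc(OC)cc2c1[C@H](c1cc(OC)cc3c1[C@@H](c1cc(OC)cc(OC)c1)CC(=O)O3)CC(=O)O2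
F3 | step 10 | tris(3-hydroxy lactone) of 15 (C3 epimer mixtures) | COc1cc(Cl)c2c(c1)OC(=O)C(O)[C@@H]2c1cc(OC)cc2c1[C@H](c1cc(OC)cc3c1[C@@H](c1cc(OC)cc(OC)c1)C(O)C(=O)O3)C(O)C(=O)O2
F4 | step 10 | tris(3-mesyloxy lactone) of 15 (C3 epimer mixtures) | COc1cc(Cl)c2c(c1)OC(=O)C(OS(C)(=O)=O)[C@@H]2c1cc(OC)cc2c1[C@H](c1cc(OC)cc3c1[C@@H](c1cc(OC)cc(OC)c1)C(OS(C)(=O)=O)C(=O)O3)C(OS(C)(=O)=O)C(=O)O2
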